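The partner is the limiting reagent of the larch run: its charge of 0.320 M stands below the 0.400 M of substrate, so the larch run has a ceiling of 80.0 % of the substrate charged.

| setting | ash | oak | cedar | larch |
|---|---|---|---|---|
| substrate | 0.400 M | 0.400 M | 0.400 M | 0.400 M |
| partner | 0.320 M | 0.960 M | 0.320 M | 0.320 M |
| free catalyst | 0.0200 M | 0.0200 M | 0.0100 M | 0.0200 M |
| time |  |  |  | 48 h |

| run | time / h | [product] / M |
|---|---|---|
| ash run | 0.29 | 0 |
| ash run | 0.87 | 0.0046 |
| ash run | 1.7 | 0.0187 |
| ash run | 2.6 | 0.0422 |
| ash run | 3.8 | 0.0740 |
| ash run | 5.0 | 0.1074 |
| ash run | 6.5 | 0.1446 |
| ash run | 8.0 | 0.1759 |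
| oak run | 0.29 | 0.0058 |
| oak run | 0.87 | 0.0442 |
| oak run | 1.7 | 0.1294 |
| oak run | 2.6 | 0.2184 |
| oak run | 3.8 | 0.3027 |
| oak run | 5.0 | 0.3472 |
| oak run | 6.5 | 0.3777 |
| oak run | 8.0 | 0.3885 |
| cedar run | 0.29 | 0.0010 |
| cedar run | 0.87 | 0.0020 |
| cedar run | 1.7 | 0.0073 |
| cedar run | 2.6 | 0.0156 |
| cedar run | 3.8 | 0.0359 |
| cedar run | 5.0 | 0.0580 |
| cedar run | 6.5 | 0.0837 |
| cedar run | 8.0 | 0.1129 |

(readings scatter by 0.001 M)

- Overall: substrate + partner -> product, with free catalyst as catalyst.
- Constant volume, constant temperature.
- An order is taken over about fifteen percent of the charge, up and down.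

- how the opening rate goes with [partner] round the charge of the ash run: the exponent of the rate at two percent of substrate gone to product
- how the opening rate goes with [free catalyst] round the charge of the ash run: the exponent of the rate at two percent of substrate gone to product
- product in the larch run at 48 h, as a share of the substrate charged

I turn the question round: what would have to be true for the larch run to stand at a share of 0.7 at 48 h? Substrate and partner fall together, so c(substrate) − c(partner) stays at 0.0800 M in that run. I assume a rate proportional to c(substrate)·c(partner) with a steady coefficient, which makes ln(c(substrate)/c(partner)) climb in a straight line. The time for it to climb by one is the tail lifetime 16.3 h, the lifetime of a nearly pseudo-first-order tail, and it goes inversely with that difference. I read it from the last two oak readings, where the difference is 0.560 M and the free catalyst charge equals that of the larch run, and scale it to the larch run.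

The larch run repeats the ash charge, so I start from the ash run at 8.0 h, where the ratio reads 1.56. A share of 0.7 at 48 h would need a tail lifetime of 60.9 h. The last two ash readings give 22.8 h, which is shorter, so the larch run stands far from that outcome. Going forward with 16.3 h, the value read in the oak tail, the remaining time holds 2.45 lifetimes. On this estimate that leaves 0.00469 M of partner in the larch run, and my reckoning is 78.8 %.

The forecast gives an order of 1 in partner, an order of 0.72 in free catalyst and 78 % for the larch run, “with the risk on the low side”. My share lies above its share.

The flask gives an order of 1.0 in partner, an order of 0.66 in free catalyst and 78.9 % for the larch run, which is 1.1 percentage points below the ceiling.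

    2 active catalyst ⇌ catalyst dimer, settled at all times (108.0 L mol⁻¹)
    catalyst dimer + substrate + partner → product + catalyst dimer (39.96 L² mol⁻² h⁻¹)
    substrate + partner + product → 2 product (1.840 L² mol⁻² h⁻¹)
    free catalyst + partner → active catalyst + partner (2.167 L mol⁻¹ h⁻¹)

The slowness of the step from free catalyst to active catalyst changes the larch share by little. The larch share leaves 0.00458 M of partner, which over the same time means a tail lifetime of 16.2 h against my 16.3 h. The cedar run, charged with 0.0100 M of free catalyst, has the same difference between charges, and between a quarter and half of its substrate turned, at 7.32 h and 13.8 h, its lifetime comes to 32.4 h, twice the 16.3 h of my reckoning.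

The runs come from a simulation on assumed constants; the scatter is artificial.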